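**Plan**

- The naphthalene is numbered with the aryl group on C1, the benzyl group on C2 and the hydroxyl on C3. Ring A is the new carbocycle, ring B the oxygenated benzo ring, ring C the aryl group on C1 and ring D the arene of the benzyl group.
- Retrosynthesis: the three phenols are masked as benzyl ethers and ring A is cut at C4–C4a to give an open-chain 4,4-diaryl-3-benzyl-1,1-dimethoxybutan-2-one. This cut is possible because ring B, seen from C8a, is a 4-oxy-3,5-dimethoxyphenyl group whose two ortho carbons are equivalent and each lies ortho to one methoxy group and para to the other, so C4a can form without a regiochemical choice.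
- The chain is then cut at C2–CH2 (enolate benzylation), at C1–ring C (conjugate addition of an arylboronic acid) and at C1–C2 (Claisen–Schmidt condensation of O-benzylsyringaldehyde with 1,1-dimethoxypropan-2-one).
- Forward order: enone, 1,4-arylation, α-benzylation, acid-mediated closure and aromatisation of ring A (the only ring formed), then hydrogenolysis.
- Stereochemistry: the target has no stereocentre. The two sp3 centres of the open-chain precursor are made without control and disappear when ring A aromatises.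

Key step: step 8

Assumption: the structure defines no configuration for the C1–ring C axis, so no control of this axis is attempted and the compound is made as the racemate if rotation about it is slow.

**Route**

Step 1
Reactants: 1 syringaldehyde (4-hydroxy-3,5-dimethoxybenzaldehyde)
Product: 2 4-(benzyloxy)-3,5-dimethoxybenzaldehyde
Conditions: BnBr, K2CO3, DMF, 60 °C
Reagents that add atoms: benzyl bromide, BrCc1ccccc1
Why: Williamson ether synthesis of the phenoxide with a benzylic bromide, to which the aldehyde is inert under carbonate conditions.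

Step 2
Reactants: 2 4-(benzyloxy)-3,5-dimethoxybenzaldehyde; 3 1,1-dimethoxypropan-2-one
Product: 5 (E)-4-[4-(benzyloxy)-3,5-dimethoxyphenyl]-1,1-dimethoxybut-3-en-2-one, via β-hydroxy ketone 4 (not isolated)
Conditions: NaOH (10% aq), MeOH, 0 °C to rt
Reagents that add atoms: none
Why: Claisen–Schmidt aldol condensation in which only the methyl group of 3 can add to the non-enolisable aldehyde and dehydrate by E1cB to the conjugated E-enone, the acetal being stable to base.

Step 3
Reactants: 6 4-bromo-3-methoxyphenol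
Product: 7 4-(benzyloxy)-1-bromo-2-methoxybenzene
Conditions: BnBr, K2CO3, acetone, reflux
Reagents that add atoms: benzyl bromide, BrCc1ccccc1
Why: Williamson ether synthesis on an unhindered phenol, leaving the aryl bromide untouched.

Step 4
Reactants: 7 4-(benzyloxy)-1-bromo-2-methoxybenzene
Product: 10 [4-(benzyloxy)-2-methoxyphenyl]boronic acid, via aryllithium 8 (not isolated), via lithium triisopropoxyborate 9 (not isolated)
Conditions: n-BuLi, THF, −78 °C; B(OiPr)3, −78 °C to rt; 1 M HCl, 0 °C
Reagents that add atoms: triisopropyl borate, CC(C)OB(OC(C)C)OC(C)C; water, O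
Why: Bromine–lithium exchange at −78 °C outruns deprotonation of the benzyl ether, and trapping of the aryllithium by the borate followed by mild acidic hydrolysis of the ate complex is the standard lithiation–borylation route to arylboronic acids.

Step 5
Reactants: 5 (E)-4-[4-(benzyloxy)-3,5-dimethoxyphenyl]-1,1-dimethoxybut-3-en-2-one; 10 [4-(benzyloxy)-2-methoxyphenyl]boronic acid
Product: 11 4-[4-(benzyloxy)-3,5-dimethoxyphenyl]-4-[4-(benzyloxy)-2-methoxyphenyl]-1,1-dimethoxybutan-2-one (racemic)
Conditions: [Rh(cod)Cl]2 (3 mol%), KOH (0.5 equiv), 10 (2 equiv), 1,4-dioxane/H2O 10:1, 50 °C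
Reagents that add atoms: none
Why: Hayashi–Miyaura 1,4-addition, in which an aryl complex of monovalent rhodium inserts the β-aryl enone and water protonates the rhodium enolate; the achiral diene ligand gives the new stereocentre as a racemate, which suffices because this centre later becomes aromatic C1.

Step 6
Reactants: 12 [4-(benzyloxy)-3-methoxyphenyl]methanol (commercial O-benzylvanillyl alcohol)
Product: 13 1-(benzyloxy)-4-(bromomethyl)-2-methoxybenzene
Conditions: PBr3 (0.4 equiv), CH2Cl2, 0 °C; used at once
Reagents that add atoms: phosphorus tribromide, BrP(Br)Br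
Why: PBr3 activates the electron-rich benzylic alcohol as a phosphite that bromide displaces readily, the usual conversion of benzylic alcohols into bromides.

Step 7
Reactants: 11 4-[4-(benzyloxy)-3,5-dimethoxyphenyl]-4-[4-(benzyloxy)-2-methoxyphenyl]-1,1-dimethoxybutan-2-one; 13 1-(benzyloxy)-4-(bromomethyl)-2-methoxybenzene
Product: 15 4-[4-(benzyloxy)-3,5-dimethoxyphenyl]-4-[4-(benzyloxy)-2-methoxyphenyl]-3-[4-(benzyloxy)-3-methoxybenzyl]-1,1-dimethoxybutan-2-one (mixture of diastereomers), via lithium enolate 14 (not isolated)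
Conditions: LiN(SiMe3)2 (1.1 equiv), THF, −78 °C; then 13, DMPU, −78 to 0 °C
Reagents that add atoms: none
Why: Ketone enolate alkylation, in which deprotonation takes place at the C3 methylene (the acetal C–H would lead to a disfavoured dialkoxy-substituted enolate) and the benzylic bromide is a reactive SN2 partner; the second stereocentre forms without control, which is acceptable because both centres are later erased.

Step 8
Reactants: 15 4-[4-(benzyloxy)-3,5-dimethoxyphenyl]-4-[4-(benzyloxy)-2-methoxyphenyl]-3-[4-(benzyloxy)-3-methoxybenzyl]-1,1-dimethoxybutan-2-one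
Product: 17 7-(benzyloxy)-4-[4-(benzyloxy)-2-methoxyphenyl]-3-[4-(benzyloxy)-3-methoxybenzyl]-6,8-dimethoxynaphthalen-2-ol, via methoxytetralone 16 (not isolated)
Conditions: p-TsOH·H2O (0.2 equiv), toluene (0.02 M), 80 °C
Reagents that add atoms: none
Why: Acid ionises the dimethyl acetal to an α-acyl oxocarbenium ion at C4, an ortho carbon of ring B attacks it (C4–C4a bond) to give methoxytetralone 16, and enolisation of the C3 ketone toward C2, ionisation of the now benzylic C4 methoxy group and loss of the doubly benzylic C1 proton aromatise ring A, so the aldehyde oxidation level of the acetal supplies the unsaturation and the C3 oxygen remains as the naphthol. The closest known reaction type is the Bradsher-type cyclodehydration of aryl-tethered keto-acetals and aldehydes onto electron-rich arenes. Ring A closes by a six-membered intramolecular Friedel–Crafts alkylation, 6-exo with respect to the oxocarbenium carbon and with the arene π-bond inside the new ring. No stereocentre is created that survives, since the three sp3 carbons of 16 all become aromatic. The step needs chemoselectivity among three arenes that can each reach the cation through a six-membered transition state: the attacking carbon of ring B is ortho to one methoxy group and para to the other, the ortho carbons of ring D are each activated by only one methoxy group, and the free ortho carbon of ring C is meta to both of its oxygens, while the equivalence of the two ortho carbons of ring B removes any regiochemical question. High dilution and the low acid loading are chosen to keep the electron-rich naphthol from intermolecular alkylation and to leave the benzyl ethers in place.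

Step 9
Reactants: 17 7-(benzyloxy)-4-[4-(benzyloxy)-2-methoxyphenyl]-3-[4-(benzyloxy)-3-methoxybenzyl]-6,8-dimethoxynaphthalen-2-ol
Product: 18 4-(4-hydroxy-2-methoxyphenyl)-3-(4-hydroxy-3-methoxybenzyl)-6,8-dimethoxynaphthalene-2,7-diol (CNP0000246.0)
Conditions: H2 (1 atm), 10% Pd/C, EtOAc/MeOH, rt
Reagents that add atoms: none
Why: Catalytic hydrogenolysis cleaves the three aryl benzyl ethers, while the methyl ethers, the diarylmethane C–C bonds and the naphthalene core are inert at atmospheric pressure.

**Compound list**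

1 | syringaldehyde (4-hydroxy-3,5-dimethoxybenzaldehyde) | COc1cc(C=O)cc(OC)c1O | starting material
2 | 4-(benzyloxy)-3,5-dimethoxybenzaldehyde | COc1cc(C=O)cc(OC)c1OCc1ccccc1 | intermediate
3 | 1,1-dimethoxypropan-2-one | CC(=O)C(OC)OC | starting material
4 | 4-[4-(benzyloxy)-3,5-dimethoxyphenyl]-4-hydroxy-1,1-dimethoxybutan-2-one (racemic, not isolated) | COC(OC)C(=O)CC(O)c1cc(OC)c(OCc2ccccc2)c(OC)c1 | intermediate
5 | (E)-4-[4-(benzyloxy)-3,5-dimethoxyphenyl]-1,1-dimethoxybut-3-en-2-one | COC(OC)C(=O)/C=C/c1cc(OC)c(OCc2ccccc2)c(OC)c1 | intermediate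
6 | 4-bromo-3-methoxyphenol | COc1cc(O)ccc1Br | starting material
7 | 4-(benzyloxy)-1-bromo-2-methoxybenzene | COc1cc(OCc2ccccc2)ccc1Br | intermediate
8 | [4-(benzyloxy)-2-methoxyphenyl]lithium (not isolated) | [Li]c1ccc(OCc2ccccc2)cc1OC | intermediate
9 | lithium [4-(benzyloxy)-2-methoxyphenyl]triisopropoxyborate (not isolated) | [Li+].CC(C)O[B-](OC(C)C)(OC(C)C)c1ccc(OCc2ccccc2)cc1OC | intermediate
10 | [4-(benzyloxy)-2-methoxyphenyl]boronic acid | COc1cc(OCc2ccccc2)ccc1B(O)O | intermediate
11 | 4-[4-(benzyloxy)-3,5-dimethoxyphenyl]-4-[4-(benzyloxy)-2-methoxyphenyl]-1,1-dimethoxybutan-2-one (racemic) | COC(OC)C(=O)CC(c1cc(OC)c(OCc2ccccc2)c(OC)c1)c1ccc(OCc2ccccc2)cc1OC | intermediate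
12 | [4-(benzyloxy)-3-methoxyphenyl]methanol | COc1cc(CO)ccc1OCc1ccccc1 | starting material
13 | 1-(benzyloxy)-4-(bromomethyl)-2-methoxybenzene | COc1cc(CBr)ccc1OCc1ccccc1 | intermediate
14 | lithium enolate of 11 at C2–C3 (not isolated) | [Li]OC(=CC(c1cc(OC)c(OCc2ccccc2)c(OC)c1)c1ccc(OCc2ccccc2)cc1OC)C(OC)OC | intermediate
15 | 4-[4-(benzyloxy)-3,5-dimethoxyphenyl]-4-[4-(benzyloxy)-2-methoxyphenyl]-3-[4-(benzyloxy)-3-methoxybenzyl]-1,1-dimethoxybutan-2-one (mixture of diastereomers) | COC(OC)C(=O)C(Cc1ccc(OCc2ccccc2)c(OC)c1)C(c1cc(OC)c(OCc2ccccc2)c(OC)c1)c1ccc(OCc2ccccc2)cc1OC | intermediate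
16 | 7-(benzyloxy)-4-[4-(benzyloxy)-2-methoxyphenyl]-3-[4-(benzyloxy)-3-methoxybenzyl]-1,6,8-trimethoxy-3,4-dihydronaphthalen-2(1H)-one (mixture of diastereomers, not isolated) | COC1C(=O)C(Cc2ccc(OCc3ccccc3)c(OC)c2)C(c2ccc(OCc3ccccc3)cc2OC)c2cc(OC)c(OCc3ccccc3)c(OC)c12 | intermediate
17 | 7-(benzyloxy)-4-[4-(benzyloxy)-2-methoxyphenyl]-3-[4-(benzyloxy)-3-methoxybenzyl]-6,8-dimethoxynaphthalen-2-ol | Oc1cc2c(OC)c(OCc3ccccc3)c(OC)cc2c(-c2ccc(OCc3ccccc3)cc2OC)c1Cc1ccc(OCc2ccccc2)c(OC)c1 | intermediate
18 | 4-(4-hydroxy-2-methoxyphenyl)-3-(4-hydroxy-3-methoxybenzyl)-6,8-dimethoxynaphthalene-2,7-diol (CNP0000246.0) | COc1cc(Cc2c(O)cc3c(OC)c(O)c(OC)cc3c2-c2ccc(O)cc2OC)ccc1O | target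

**Step count and risks**

Total steps: 9. Longest linear sequence: 6 steps (steps 1, 2, 5, 7, 8, 9, or equally steps 3, 4, 5, 7, 8, 9).

Steps most likely to fail:

1. Step 8. The oxocarbenium ion may close onto ring D instead of ring B, benzyl groups may be lost or migrate under acid, or the product naphthol may be alkylated by a second cation. The fallback sets out from ketone 11 and comes back at naphthol 17. It carries the benzylic carbon through the ring closure as a ketone, whose carbonyl is conjugated with ring D and deactivates both of its ortho carbons. Enolate 14, formed from 11 as in step 7, would be C-acylated in toluene with 4-(benzyloxy)-3-methoxybenzoyl chloride F1, itself made from commercial 4-(benzyloxy)-3-methoxybenzoic acid with (COCl)2 and catalytic DMF. This should give 1-[4-(benzyloxy)-3-methoxyphenyl]-2-{[4-(benzyloxy)-3,5-dimethoxyphenyl][4-(benzyloxy)-2-methoxyphenyl]methyl}-4,4-dimethoxybutane-1,3-dione F2. The acid treatment of step 8 should then close only onto ring B and give [6-(benzyloxy)-1-[4-(benzyloxy)-2-methoxyphenyl]-3-hydroxy-5,7-dimethoxynaphthalen-2-yl][4-(benzyloxy)-3-methoxyphenyl]methanone F3. Its naphthol would be converted with ClCO2Et and Et3N into 7-(benzyloxy)-4-[4-(benzyloxy)-2-methoxyphenyl]-3-[4-(benzyloxy)-3-methoxybenzoyl]-6,8-dimethoxynaphthalen-2-yl ethyl carbonate F4. NaBH4 in aqueous THF should reduce the ketone, after which carbonate transfer and elimination give an ortho-quinone methide that is reduced in turn to the methylene compound 17.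

2. Step 7. Alkylation at the hindered α-carbon next to the diarylmethyl group may stall, the enolate may react at oxygen, or the labile benzylic bromide may decompose first. The fallback sets out from ketone 11 and comes back at keto-acetal 15. It replaces the SN2 alkylation by an aldol addition, which is less sensitive to hindrance, followed by removal of the oxygen. Enolate 14 would add at −78 °C to commercial 4-(benzyloxy)-3-methoxybenzaldehyde to give 3-{[4-(benzyloxy)-3-methoxyphenyl](hydroxy)methyl}-4-[4-(benzyloxy)-3,5-dimethoxyphenyl]-4-[4-(benzyloxy)-2-methoxyphenyl]-1,1-dimethoxybutan-2-one F5. MsCl and Et3N would convert it into its methanesulfonate F6, and DBU should eliminate this to 3-[4-(benzyloxy)-3-methoxybenzylidene]-4-[4-(benzyloxy)-3,5-dimethoxyphenyl]-4-[4-(benzyloxy)-2-methoxyphenyl]-1,1-dimethoxybutan-2-one F7. Conjugate reduction of the enone with [(Ph3P)CuH]6 in wet toluene, which leaves benzyl ethers untouched, should then give 15.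

3. Step 5. Protodeboronation of the electron-rich, ortho-substituted boronic acid may outpace transmetalation, and insertion of the electron-rich β-aryl enone may be slow. The fallback sets out from bromide 7 and enone 5 and comes back at ketone 11. It uses an organocopper conjugate addition in place of the rhodium–boron chemistry. Bromide 7 with Mg in THF would give [4-(benzyloxy)-2-methoxyphenyl]magnesium bromide F8. Its addition to 5 at −78 °C with catalytic CuBr·SMe2 and Me3SiCl should give {[4-[4-(benzyloxy)-3,5-dimethoxyphenyl]-4-[4-(benzyloxy)-2-methoxyphenyl]-1,1-dimethoxybut-2-en-2-yl]oxy}trimethylsilane F9. Brief treatment with 1 M HCl in THF at 0 °C, which the α-keto acetal should survive, would hydrolyse the silyl enol ether to 11.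

Further compounds

F1 | step 8 | 4-(benzyloxy)-3-methoxybenzoyl chloride | COc1cc(C(Cl)=O)ccc1OCc1ccccc1
F2 | step 8 | 1-[4-(benzyloxy)-3-methoxyphenyl]-2-{[4-(benzyloxy)-3,5-dimethoxyphenyl][4-(benzyloxy)-2-methoxyphenyl]methyl}-4,4-dimethoxybutane-1,3-dione | COC(OC)C(=O)C(C(=O)c1ccc(OCc2ccccc2)c(OC)c1)C(c1cc(OC)c(OCc2ccccc2)c(OC)c1)c1ccc(OCc2ccccc2)cc1OC
F3 | step 8 | [6-(benzyloxy)-1-[4-(benzyloxy)-2-methoxyphenyl]-3-hydroxy-5,7-dimethoxynaphthalen-2-yl][4-(benzyloxy)-3-methoxyphenyl]methanone | Oc1cc2c(OC)c(OCc3ccccc3)c(OC)cc2c(-c2ccc(OCc3ccccc3)cc2OC)c1C(=O)c1ccc(OCc2ccccc2)c(OC)c1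
F4 | step 8 | 7-(benzyloxy)-4-[4-(benzyloxy)-2-methoxyphenyl]-3-[4-(benzyloxy)-3-methoxybenzoyl]-6,8-dimethoxynaphthalen-2-yl ethyl carbonate | CCOC(=O)Oc1cc2c(OC)c(OCc3ccccc3)c(OC)cc2c(-c2ccc(OCc3ccccc3)cc2OC)c1C(=O)c1ccc(OCc2ccccc2)c(OC)c1
F5 | step 7 | 3-{[4-(benzyloxy)-3-methoxyphenyl](hydroxy)methyl}-4-[4-(benzyloxy)-3,5-dimethoxyphenyl]-4-[4-(benzyloxy)-2-methoxyphenyl]-1,1-dimethoxybutan-2-one | COC(OC)C(=O)C(C(O)c1ccc(OCc2ccccc2)c(OC)c1)C(c1cc(OC)c(OCc2ccccc2)c(OC)c1)c1ccc(OCc2ccccc2)cc1OC
F6 | step 7 | methanesulfonate of F5 | COC(OC)C(=O)C(C(OS(C)(=O)=O)c1ccc(OCc2ccccc2)c(OC)c1)C(c1cc(OC)c(OCc2ccccc2)c(OC)c1)c1ccc(OCc2ccccc2)cc1OC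
F7 | step 7 | 3-[4-(benzyloxy)-3-methoxybenzylidene]-4-[4-(benzyloxy)-3,5-dimethoxyphenyl]-4-[4-(benzyloxy)-2-methoxyphenyl]-1,1-dimethoxybutan-2-one | COC(OC)C(=O)C(=Cc1ccc(OCc2ccccc2)c(OC)c1)C(c1cc(OC)c(OCc2ccccc2)c(OC)c1)c1ccc(OCc2ccccc2)cc1OC
F8 | step 5 | [4-(benzyloxy)-2-methoxyphenyl]magnesium bromide | COc1cc(OCc2ccccc2)ccc1[Mg]Br
F9 | step 5 | {[4-[4-(benzyloxy)-3,5-dimethoxyphenyl]-4-[4-(benzyloxy)-2-methoxyphenyl]-1,1-dimethoxybut-2-en-2-yl]oxy}trimethylsilane | COC(OC)C(O[Si](C)(C)C)=CC(c1cc(OC)c(OCc2ccccc2)c(OC)c1)c1ccc(OCc2ccccc2)cc1OC
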